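**Retrosynthetic overview**

- Target 12 comes from the 5-hydroxyisoflavone 10 by removal of the C5 oxygen through its triflate 11.
- 10 comes from cyclobutenone 7 by thermal ring expansion. The strategy rests on ring A (C4a, C5, C6, C7, C8, C8a) and its three adjacent methoxy groups on C6, C7 and C8. C5 to C8 are the four ring carbons of dimethyl squarate, C4a and C8a are C3 and C2 of a 4-pyranone, and the new bond is C5–C4a.
- 7 comes from carbinol 6 by O-methylation, and 6 from dimethyl squarate 4 and the C6-lithiated 3-aryl-4-pyranone 5.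
- Pyranone 3 comes from bromopyranone 1 and boronic acid 2 by Suzuki coupling.
- Ring order: the aryl ring and the pyranone ring are bought, and ring A is closed last, in step 4.

Key step: step 4

Assumption: 3-bromo-4H-pyran-4-one (1) is taken as purchasable; bicyclic compounds carry chromone numbering; 6 and 7 are racemic, and their single stereocenter is destroyed in step 4, so the achiral target needs no stereocontrol.

**Route**

Step 1
Reactants: 1 3-bromo-4H-pyran-4-one; 2 (3,4,5-trimethoxyphenyl)boronic acid
Product: 3 3-(3,4,5-trimethoxyphenyl)-4H-pyran-4-one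
Conditions: PdCl2(dppf) (3 mol %), K3PO4, 1,4-dioxane–H2O (10:1), 80 °C, Ar
Reagents that add atoms: none
Why: Suzuki–Miyaura coupling, in which zerovalent palladium inserts into the C–Br bond at the α-carbon of the vinylogous ester as it does in 3-halochromones, while the phosphate base and the small share of water limit hydroxide attack on the pyranone ring.

Step 2
Reactants: 3 3-(3,4,5-trimethoxyphenyl)-4H-pyran-4-one; 4 dimethyl squarate (3,4-dimethoxycyclobut-3-ene-1,2-dione)
Product: 6 rac-4-hydroxy-2,3-dimethoxy-4-[4-oxo-5-(3,4,5-trimethoxyphenyl)-4H-pyran-2-yl]cyclobut-2-en-1-one, via C6-lithiated pyranone 5 (not isolated)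
Conditions: lithium 2,2,6,6-tetramethylpiperidide (from n-BuLi and 2,2,6,6-tetramethylpiperidine, THF, 0 °C), THF, −78 °C, 20 min; then cannulation into 4 in THF, −78 °C; aq NH4Cl, −78 °C to rt
Reagents that add atoms: none
Why: Deprotonative lithiation of a γ-pyrone at an oxygen-bound sp2 C–H (as at C2 of chromones) followed by 1,2-addition to one of the two equivalent squarate carbonyls; the bulky amide should take the unhindered C6–H and not the aryl-flanked C2–H, inverse addition and a cold quench should prevent double addition, and the carbinol stereocenter forms without control (racemate), which does not matter.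

Step 3
Reactants: 6 rac-4-hydroxy-2,3-dimethoxy-4-[4-oxo-5-(3,4,5-trimethoxyphenyl)-4H-pyran-2-yl]cyclobut-2-en-1-one
Product: 7 rac-2,3,4-trimethoxy-4-[4-oxo-5-(3,4,5-trimethoxyphenyl)-4H-pyran-2-yl]cyclobut-2-en-1-one
Conditions: MeI, Ag2O, 4 Å molecular sieves, MeCN, rt, dark
Reagents that add atoms: iodomethane, CI
Why: Purdie methylation of the tertiary cyclobutenol under nearly neutral conditions, which avoids a free alkoxide that could cleave the strained ring and uses an alkylating agent too weak to methylate the pyranone carbonyl oxygen.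

Step 4
Reactants: 7 rac-2,3,4-trimethoxy-4-[4-oxo-5-(3,4,5-trimethoxyphenyl)-4H-pyran-2-yl]cyclobut-2-en-1-one
Product: 10 5-hydroxy-6,7,8-trimethoxy-3-(3,4,5-trimethoxyphenyl)-4H-chromen-4-one, via (Z)-dienylketene 8 (not isolated), via 4aH-chromene-4,5-dione 9 (not isolated)
Conditions: degassed p-xylene (0.02 M), 138 °C, Ar
Reagents that add atoms: none
Why: Moore rearrangement: thermal conrotatory four-electron opening of the cyclobutenone C1–C4 bond, with the C4 methoxy group turning outward as donor substituents do, should give dienylketene 8 with the pyranonyl group on the ketene side ((Z) geometry). In 8 the ketene C=C, the central enol-ether C=C and the pyranone C2=C3 bond form a hexatriene, and a thermal disrotatory six-electron electrocyclization joins the electrophilic ketene carbon (future C5) to the nucleophilic β-carbon of the pyranone enol ether (future C4a), closing ring A as the cyclohexa-2,4-dienone 9. The C4a hydrogen of 9 lies between two carbonyl groups, so enolization to the hydrogen-bonded C5 phenol 10 should be fast and irreversible; the stereocenter of 7 is lost and no new one is formed. The closest known reactions are the ring expansions of 4-aryl-, 4-heteroaryl- and 4-alkenyl-4-alkoxycyclobutenones from squarates to hydroquinone monoethers; a 4-pyranon-2-yl group has not been tried, but it should react as an alkenyl group that gives up less aromatic stabilisation than furyl or phenyl. The step needs outward torquoselectivity of the methoxy group, which its donor character secures, and a single site of closure, which is secured because the other neighbour of the pyranone attachment carbon is the ring oxygen. The two squarate methoxy groups end on C6 and C7 and the methylated carbinol oxygen on C8.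

Step 5
Reactants: 10 5-hydroxy-6,7,8-trimethoxy-3-(3,4,5-trimethoxyphenyl)-4H-chromen-4-one
Product: 11 6,7,8-trimethoxy-4-oxo-3-(3,4,5-trimethoxyphenyl)-4H-chromen-5-yl trifluoromethanesulfonate
Conditions: Tf2O, pyridine, CH2Cl2, 0 °C to rt
Reagents that add atoms: trifluoromethanesulfonic anhydride, O=S(=O)(OS(=O)(=O)C(F)(F)F)C(F)(F)F
Why: O-sulfonylation (triflation) of the only hydroxyl group, as practised on 5-hydroxyflavones, with pyridine breaking the hydrogen bond to the C4 carbonyl and any triflation of the carbonyl oxygen reverting on aqueous work-up.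

Step 6
Reactants: 11 6,7,8-trimethoxy-4-oxo-3-(3,4,5-trimethoxyphenyl)-4H-chromen-5-yl trifluoromethanesulfonate
Product: 12 6,7,8-trimethoxy-3-(3,4,5-trimethoxyphenyl)-4H-chromen-4-one (target)
Conditions: Pd(OAc)2 (5 mol %), dppf, HCO2H, Et3N, DMF, 70 °C
Reagents that add atoms: none
Why: Palladium-catalysed formate reduction of an aryl triflate, in which zerovalent palladium inserts into the C5–O bond (helped by the neighbouring carbonyl), formate delivers hydride with loss of CO2 and reductive elimination gives C5–H, leaving the methyl ethers and the chromone enone untouched.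

**Compound list**

1 | 3-bromo-4H-pyran-4-one | O=c1ccocc1Br | starting material
2 | (3,4,5-trimethoxyphenyl)boronic acid | COc1cc(B(O)O)cc(OC)c1OC | starting material
3 | 3-(3,4,5-trimethoxyphenyl)-4H-pyran-4-one | COc1cc(-c2coccc2=O)cc(OC)c1OC | intermediate
4 | dimethyl squarate (3,4-dimethoxycyclobut-3-ene-1,2-dione) | COC1=C(OC)C(=O)C1=O | starting material
5 | 6-lithio-3-(3,4,5-trimethoxyphenyl)-4H-pyran-4-one | [Li]c1cc(=O)c(-c2cc(OC)c(OC)c(OC)c2)co1 | intermediate
6 | rac-4-hydroxy-2,3-dimethoxy-4-[4-oxo-5-(3,4,5-trimethoxyphenyl)-4H-pyran-2-yl]cyclobut-2-en-1-one | COC1=C(OC)C(O)(c2cc(=O)c(-c3cc(OC)c(OC)c(OC)c3)co2)C1=O | intermediate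
7 | rac-2,3,4-trimethoxy-4-[4-oxo-5-(3,4,5-trimethoxyphenyl)-4H-pyran-2-yl]cyclobut-2-en-1-one | COC1=C(OC)C(OC)(c2cc(=O)c(-c3cc(OC)c(OC)c(OC)c3)co2)C1=O | intermediate
8 | (Z)-2,3,4-trimethoxy-4-[4-oxo-5-(3,4,5-trimethoxyphenyl)-4H-pyran-2-yl]buta-1,3-dien-1-one | COC(=C=O)/C(OC)=C(/OC)c1cc(=O)c(-c2cc(OC)c(OC)c(OC)c2)co1 | intermediate
9 | rac-6,7,8-trimethoxy-3-(3,4,5-trimethoxyphenyl)-4aH-chromene-4,5-dione | COC1=C(OC)C(=O)C2C(=O)C(-c3cc(OC)c(OC)c(OC)c3)=COC2=C1OC | intermediate
10 | 5-hydroxy-6,7,8-trimethoxy-3-(3,4,5-trimethoxyphenyl)-4H-chromen-4-one | COc1cc(-c2coc3c(OC)c(OC)c(OC)c(O)c3c2=O)cc(OC)c1OC | intermediate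
11 | 6,7,8-trimethoxy-4-oxo-3-(3,4,5-trimethoxyphenyl)-4H-chromen-5-yl trifluoromethanesulfonate | COc1cc(-c2coc3c(OC)c(OC)c(OC)c(OS(=O)(=O)C(F)(F)F)c3c2=O)cc(OC)c1OC | intermediate
12 | 6,7,8-trimethoxy-3-(3,4,5-trimethoxyphenyl)-4H-chromen-4-one | COc1cc(-c2coc3c(OC)c(OC)c(OC)cc3c2=O)cc(OC)c1OC | target

**Step count and risks**

Total step count: 6. Longest linear sequence: 6 steps (1 to 12).

Steps most likely to fail:

1. Step 2. Deprotonation at the aryl-flanked C2–H may compete with deprotonation at C6–H; this would put the aryl group beside the cyclobutenone and block the carbon needed for ring closure. The lithiated pyranone may also add to pyranone not yet deprotonated. The fallback removes the regiochemical question by using a symmetric pyranone and bringing in the aryl group last; it sets out from 4 and comes back at 10. 4H-Pyran-4-one F1, whose two oxygen-bound CH groups are equivalent, would be lithiated as in step 2 to 2-lithio-4H-pyran-4-one F2 and added to 4 to give 4-hydroxy-2,3-dimethoxy-4-(4-oxo-4H-pyran-2-yl)cyclobut-2-en-1-one F3. Methylation with MeI and Ag2O would give 2,3,4-trimethoxy-4-(4-oxo-4H-pyran-2-yl)cyclobut-2-en-1-one F4. Heating in p-xylene should then lead through (Z)-2,3,4-trimethoxy-4-(4-oxo-4H-pyran-2-yl)buta-1,3-dien-1-one F5 and 6,7,8-trimethoxy-4aH-chromene-4,5-dione F6 to 5-hydroxy-6,7,8-trimethoxy-4H-chromen-4-one F7. Dimethylamine in EtOH would open the pyranone ring to (E)-3-(dimethylamino)-1-(2,6-dihydroxy-3,4,5-trimethoxyphenyl)prop-2-en-1-one F8, whose two hydroxyl groups are equivalent. I2 in CHCl3 would close it again to 5-hydroxy-3-iodo-6,7,8-trimethoxy-4H-chromen-4-one F9, and Suzuki coupling of this iodide with 2 under the conditions of step 1 would give 10.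

2. Step 4. The dienylketene may be diverted before it closes onto the pyranone, by polymerisation or by inward rotation of the methoxy group, or the pyranonyl cyclobutenone may decompose at the temperature needed. The fallback gives up the ring expansion for a classical isoflavone synthesis in which ring A is bought; it sets out from 2, the only numbered compound it uses, and comes back at 12. 2,3,4-Trimethoxyphenol F10 would be acylated ortho to the hydroxyl group with AcOH and BF3·OEt2 at 90 °C to 1-(2-hydroxy-3,4,5-trimethoxyphenyl)ethan-1-one F11. Condensation with N,N-dimethylformamide dimethyl acetal in toluene at 100 °C would give (E)-3-(dimethylamino)-1-(2-hydroxy-3,4,5-trimethoxyphenyl)prop-2-en-1-one F12. I2 in CHCl3 would cyclise it to 3-iodo-6,7,8-trimethoxy-4H-chromen-4-one F13, and Suzuki coupling with 2 under the conditions of step 1 would give 12 directly.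

3. Step 3. Ring cleavage or rearrangement of the strained α-hydroxy ketone may set in on the basic silver oxide surface before the hindered tertiary hydroxyl is methylated, and the pyranone carbonyl oxygen may be alkylated in competition. The fallback leaves the carbinol free during the ring expansion and methylates afterwards; it sets out from 6 and comes back at 10. Heating 6 in degassed p-xylene under argon should open the ring with the hydroxyl group turning outward, giving (Z)-4-hydroxy-2,3-dimethoxy-4-[4-oxo-5-(3,4,5-trimethoxyphenyl)-4H-pyran-2-yl]buta-1,3-dien-1-one F14. Closure to 8-hydroxy-6,7-dimethoxy-3-(3,4,5-trimethoxyphenyl)-4aH-chromene-4,5-dione F15 and enolization would give the hydroquinone 5,8-dihydroxy-6,7-dimethoxy-3-(3,4,5-trimethoxyphenyl)-4H-chromen-4-one F16, which is kept under argon to prevent oxidation to the quinone. MeI (1 equiv) and K2CO3 in degassed acetone at rt should methylate the free C8 hydroxyl and leave the hydrogen-bonded C5 hydroxyl, giving 10.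

**Further compounds**

F1 | step 2 | 4H-pyran-4-one | O=c1ccocc1
F2 | step 2 | 2-lithio-4H-pyran-4-one | [Li]c1cc(=O)cco1
F3 | step 2 | rac-4-hydroxy-2,3-dimethoxy-4-(4-oxo-4H-pyran-2-yl)cyclobut-2-en-1-one | COC1=C(OC)C(O)(c2cc(=O)cco2)C1=O
F4 | step 2 | rac-2,3,4-trimethoxy-4-(4-oxo-4H-pyran-2-yl)cyclobut-2-en-1-one | COC1=C(OC)C(OC)(c2cc(=O)cco2)C1=O
F5 | step 2 | (Z)-2,3,4-trimethoxy-4-(4-oxo-4H-pyran-2-yl)buta-1,3-dien-1-one | COC(=C=O)/C(OC)=C(/OC)c1cc(=O)cco1
F6 | step 2 | rac-6,7,8-trimethoxy-4aH-chromene-4,5-dione | COC1=C(OC)C(=O)C2C(=O)C=COC2=C1OC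
F7 | step 2 | 5-hydroxy-6,7,8-trimethoxy-4H-chromen-4-one | COc1c(O)c2c(=O)ccoc2c(OC)c1OC
F8 | step 2 | (E)-3-(dimethylamino)-1-(2,6-dihydroxy-3,4,5-trimethoxyphenyl)prop-2-en-1-one | CN(C)/C=C/C(=O)c1c(O)c(OC)c(OC)c(OC)c1O
F9 | step 2 | 5-hydroxy-3-iodo-6,7,8-trimethoxy-4H-chromen-4-one | COc1c(O)c2c(=O)c(I)coc2c(OC)c1OC
F10 | step 4 | 2,3,4-trimethoxyphenol | COc1ccc(O)c(OC)c1OC
F11 | step 4 | 1-(2-hydroxy-3,4,5-trimethoxyphenyl)ethan-1-one | CC(=O)c1cc(OC)c(OC)c(OC)c1O
F12 | step 4 | (E)-3-(dimethylamino)-1-(2-hydroxy-3,4,5-trimethoxyphenyl)prop-2-en-1-one | CN(C)/C=C/C(=O)c1cc(OC)c(OC)c(OC)c1O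
F13 | step 4 | 3-iodo-6,7,8-trimethoxy-4H-chromen-4-one | COc1cc2c(=O)c(I)coc2c(OC)c1OC
F14 | step 3 | (Z)-4-hydroxy-2,3-dimethoxy-4-[4-oxo-5-(3,4,5-trimethoxyphenyl)-4H-pyran-2-yl]buta-1,3-dien-1-one | COC(=C=O)/C(OC)=C(/O)c1cc(=O)c(-c2cc(OC)c(OC)c(OC)c2)co1
F15 | step 3 | rac-8-hydroxy-6,7-dimethoxy-3-(3,4,5-trimethoxyphenyl)-4aH-chromene-4,5-dione | COC1=C(OC)C(=O)C2C(=O)C(-c3cc(OC)c(OC)c(OC)c3)=COC2=C1O
F16 | step 3 | 5,8-dihydroxy-6,7-dimethoxy-3-(3,4,5-trimethoxyphenyl)-4H-chromen-4-one | COc1cc(-c2coc3c(O)c(OC)c(OC)c(O)c3c2=O)cc(OC)c1OC
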